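**Plan**

- Ring numbering: C1 carries the (E)-hept-1-enyl group, C2 and C6 the carboxamides, C3 the pentyl group, and C4=C5 is the ring alkene. C2–C1–C6 with its two carboxyl carbons is a 3-alkenylglutarate (malonate end at C2, acetate end at C6), and C3–C4–C5 is C3–C2–C1 of an oct-2-ynoate that already bears the pentyl chain. This is what allows a [3+3] ring synthesis.
- Retrosynthesis: cut both amide C–N bonds and the extra ester on C2; return C3–H/C4=C5 to a C3=C4–C5=O enone (reductive alkene transposition); cut ring bonds C2–C3 and C5–C6 to give glutarate hub 6 and methyl oct-2-ynoate; cut the hub at C1–CH2 (Mukaiyama–Michael) and at C1=C2 (Knoevenagel).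
- Forward: the chain is joined in steps 1–3, the only ring closes in step 4, then C6 amide, tosylhydrazone, transposition, loss of one C2 ester, C2 amide.
- Stereochemistry: C1 from the chiral divalent-copper bis(oxazoline) catalyst; C6 by equilibration trans to C1; C3 by suprafacial hydrogen transfer from a C5 diazene formed after axial hydride delivery; C2 by protonation trans to C1 (also the thermodynamic arrangement).

Key step: step 4

Remark on naming: ring compounds are named with the ring numbering of the plan, not with lowest locants. "Upper face" is the face of the C1 heptenyl group.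

Assumption: the sense of induction of the copper catalyst on the dienylidene malonate is taken from the chelate model. The ligand antipode that gives (S)-6 is the one to use; it is written here as (S,S).

**Step 1**
Reactants: 1 (E)-oct-2-enal; 2 dimethyl malonate
Product: 3 dimethyl 2-[(E)-oct-2-enylidene]malonate
Conditions: TiCl4 (2 equiv), pyridine (4 equiv), THF, 0 °C to rt
Reagents that add atoms: none
Why: Knoevenagel condensation under TiCl4/pyridine activation, which joins enals and malonates at low temperature without conjugate addition to the diene product; the E-alkene of 1 is untouched and the new alkylidene carbon carries two identical esters, so no new stereo-element arises.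

**Step 2**
Reactants: 4 S-tert-butyl thioacetate
Product: 5 1-(tert-butylsulfanyl)-1-(trimethylsilyloxy)ethene
Conditions: LiN(i-Pr)2, THF, −78 °C; then Me3SiCl, −78 °C to rt
Reagents that add atoms: chlorotrimethylsilane, C[Si](C)(C)Cl
Why: Kinetic deprotonation of the thioester and O-silylation of the lithium enolate, the standard preparation of a silyl ketene thioacetal for Mukaiyama-type additions.

**Step 3**
Reactants: 3 dimethyl 2-[(E)-oct-2-enylidene]malonate; 5 1-(tert-butylsulfanyl)-1-(trimethylsilyloxy)ethene
Product: 6 S-tert-butyl (3S,4E)-3-[bis(methoxycarbonyl)methyl]dec-4-enethioate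
Conditions: preformed Cu(SbF6)2 complex (10 mol%) of 2,2-bis[(4S)-4-tert-butyl-4,5-dihydrooxazol-2-yl]propane, (CF3)2CHOH (2 equiv), PhMe/CH2Cl2 3:1, −78 °C
Reagents that add atoms: none
Why: Catalytic enantioselective Mukaiyama–Michael addition to an alkylidene malonate: the divalent copper bis(oxazoline) complex chelates both malonate carbonyls, the tert-butyl groups screen one face of the alkylidene carbon so that the thioacetate unit should enter at the β-carbon (1,4-mode) from the open face and set C1 as S, and the fluorinated alcohol takes up the silyl group and turns the catalyst over.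

**Step 4**
Reactants: 6 S-tert-butyl (3S,4E)-3-[bis(methoxycarbonyl)methyl]dec-4-enethioate; 7 methyl oct-2-ynoate
Product: 9 dimethyl (1R,6R)-6-(tert-butylsulfanylcarbonyl)-1-[(E)-hept-1-enyl]-5-oxo-3-pentylcyclohex-3-ene-2,2-dicarboxylate, via Michael adduct 8 (not isolated)
Conditions: 7 (1.3 equiv), t-BuOK (0.2 equiv), THF/t-BuOH 5:1, 0 to 40 °C; then t-BuOK (2.0 equiv), 0 °C; aq. HCl
Reagents that add atoms: none
Why: Catalytic t-BuOK turns the malonate C–H of 6 (the only acid of pKa below about 16) into a soft carbanion that adds anti across the alkynoate at C3, and t-BuOH protonates the allenolate to give mainly Z-enoate 8 with the ester cis to C2, any E-isomer reaching it through the extended enolate; the excess t-BuOK then forms the thioester enolate, which attacks the C5 ester carbonyl and expels methoxide. The sequence joins the classical base-mediated Michael addition of malonates to alkynoates to a Dieckmann condensation, the known [3+3] entry to cyclohexane-1,3-dione-type rings, here with a thioester as enolate donor. The ring closes in a 6-(enolexo)-exo-trig mode, the only alternatives for this enolate being four-membered closures onto the malonate esters. C1 is carried in unchanged from 6, and the new C6 centre lies between two carbonyl groups, so it equilibrates through the potassium enolate and is expected to settle trans to the C1 heptenyl group on acidification. The step needs C-attack at the alkyne β-carbon without acyl transfer, and it needs the thioester, not the enoate, to be the Dieckmann donor: the alcohol co-solvent quenches the allenolate before it can attack the thioester, the bulky S-tert-butyl group makes that thioester a poor acyl acceptor, and its α-CH2 is the most acidic C–H left in 8. Deprotonation of the product as its β-keto thioester enolate should pull the closure to completion.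

**Step 5**
Reactants: 9 dimethyl (1R,6R)-6-(tert-butylsulfanylcarbonyl)-1-[(E)-hept-1-enyl]-5-oxo-3-pentylcyclohex-3-ene-2,2-dicarboxylate; 10 isobutylamine
Product: 11 dimethyl (1R,6R)-1-[(E)-hept-1-enyl]-6-(isobutylcarbamoyl)-5-oxo-3-pentylcyclohex-3-ene-2,2-dicarboxylate
Conditions: AgOCOCF3 (1.2 equiv), THF, rt, dark
Reagents that add atoms: none
Why: Silver-promoted aminolysis of an S-tert-butyl β-keto thioester: the thiophilic monovalent silver salt removes the thiolate (directly or through the acylketene) and the primary amine gives the β-keto amide at room temperature, leaving the hindered methyl esters and the β,β-disubstituted enone alone; C6 stays epimerisable and is expected trans to C1.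

**Step 6**
Reactants: 11 dimethyl (1R,6R)-1-[(E)-hept-1-enyl]-6-(isobutylcarbamoyl)-5-oxo-3-pentylcyclohex-3-ene-2,2-dicarboxylate
Product: 12 dimethyl (1R,6R)-1-[(E)-hept-1-enyl]-6-(isobutylcarbamoyl)-3-pentyl-5-(tosylhydrazono)cyclohex-3-ene-2,2-dicarboxylate
Conditions: TsNHNH2 (1.3 equiv), AcOH (cat.), MeOH, 50 °C
Reagents that add atoms: 4-methylbenzenesulfonohydrazide, Cc1ccc(cc1)S(=O)(=O)NN
Why: Acid-catalysed condensation of the enone carbonyl with tosylhydrazide to the α,β-unsaturated tosylhydrazone; the quaternary C2 blocks any drift of the C3=C4 double bond and the β,β-disubstituted enone resists conjugate addition.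

**Step 7**
Reactants: 12 dimethyl (1R,6R)-1-[(E)-hept-1-enyl]-6-(isobutylcarbamoyl)-3-pentyl-5-(tosylhydrazono)cyclohex-3-ene-2,2-dicarboxylate
Product: 15 dimethyl (1R,3R,6S)-1-[(E)-hept-1-enyl]-6-(isobutylcarbamoyl)-3-pentylcyclohex-4-ene-2,2-dicarboxylate, via N-boryl allylic tosylhydrazine 13 (not isolated), via allylic diazene 14 (not isolated)
Conditions: catecholborane (3 equiv), CHCl3, 0 °C to rt; then NaOAc·3H2O, 60 °C
Reagents that add atoms: none
Why: Alkene-transposing reduction of an α,β-unsaturated tosylhydrazone with catecholborane: hydride should add to C5 along the axial trajectory from the lower face (anti to the axial C6–H, with the C6 amide and C1 heptenyl group equatorial), sulfinate loss gives the diazene with nitrogen on the upper face, and its retro-ene loss of N2 hands the hydrogen suprafacially to the upper face of C3, which places the pentyl group on the lower face and moves the alkene to C4=C5.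

**Step 8**
Reactants: 15 dimethyl (1R,3R,6S)-1-[(E)-hept-1-enyl]-6-(isobutylcarbamoyl)-3-pentylcyclohex-4-ene-2,2-dicarboxylate
Product: 16 methyl (1R,2R,3R,6S)-1-[(E)-hept-1-enyl]-6-(isobutylcarbamoyl)-3-pentylcyclohex-4-ene-2-carboxylate
Conditions: LiCl (4 equiv), H2O (4 equiv), DMSO, 150 °C
Reagents that add atoms: none
Why: Krapcho dealkoxycarbonylation (chloride demethylation, loss of CO2, protonation of the ester enolate) removes one geminal ester under neutral conditions that spare the amide and both alkenes; the C2 enolate should be protonated on the upper face, opposite the pseudo-axial C3 pentyl group, which leaves the ester trans to the C1 heptenyl group, the arrangement that is also thermodynamically preferred should the centre equilibrate.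

**Step 9**
Reactants: 16 methyl (1R,2R,3R,6S)-1-[(E)-hept-1-enyl]-6-(isobutylcarbamoyl)-3-pentylcyclohex-4-ene-2-carboxylate; 10 isobutylamine
Product: 17 (1R,2R,3R,6S)-1-[(E)-hept-1-enyl]-N2,N6-diisobutyl-3-pentylcyclohex-4-ene-2,6-dicarboxamide
Conditions: AlMe3 (4 equiv), 10 (4 equiv), PhMe, 0 to 90 °C; then aq. HCl
Reagents that add atoms: none
Why: AlMe3-mediated aminolysis of the methyl ester by the dimethylaluminium amide of isobutylamine, a direct ester-to-amide conversion that tolerates the existing secondary amide (held as its aluminium amidate) and the alkenes and should leave the preferred C2 configuration untouched.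

**Compound list**

1 | (E)-oct-2-enal | CCCCC/C=C/C=O | starting material
2 | dimethyl malonate | COC(=O)CC(=O)OC | starting material
3 | dimethyl 2-[(E)-oct-2-enylidene]malonate | CCCCC/C=C/C=C(C(=O)OC)C(=O)OC | intermediate
4 | S-tert-butyl thioacetate | CC(=O)SC(C)(C)C | starting material
5 | 1-(tert-butylsulfanyl)-1-(trimethylsilyloxy)ethene | C=C(O[Si](C)(C)C)SC(C)(C)C | intermediate
6 | S-tert-butyl (3S,4E)-3-[bis(methoxycarbonyl)methyl]dec-4-enethioate (glutarate hub) | CCCCC/C=C/[C@@H](C(C(=O)OC)C(=O)OC)CC(=O)SC(C)(C)C | intermediate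
7 | methyl oct-2-ynoate | CCCCCC#CC(=O)OC | starting material
8 | dimethyl 2-[(S,E)-1-(2-tert-butylsulfanyl-2-oxoethyl)oct-2-enyl]-2-[(Z)-1-methoxy-1-oxooct-2-en-3-yl]malonate (Michael adduct, not isolated) | CCCCC/C=C/[C@@H](C(C(=O)OC)(C(=O)OC)/C(CCCCC)=C\C(=O)OC)CC(=O)SC(C)(C)C | intermediate
9 | dimethyl (1R,6R)-6-(tert-butylsulfanylcarbonyl)-1-[(E)-hept-1-enyl]-5-oxo-3-pentylcyclohex-3-ene-2,2-dicarboxylate (1,6-trans; keto form shown) | CCCCC/C=C/[C@H]1C(C(=O)OC)(C(=O)OC)C(CCCCC)=CC(=O)[C@@H]1C(=O)SC(C)(C)C | intermediate
10 | isobutylamine (2-methylpropan-1-amine) | CC(C)CN | starting material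
11 | dimethyl (1R,6R)-1-[(E)-hept-1-enyl]-6-(isobutylcarbamoyl)-5-oxo-3-pentylcyclohex-3-ene-2,2-dicarboxylate | CCCCC/C=C/[C@H]1C(C(=O)OC)(C(=O)OC)C(CCCCC)=CC(=O)[C@@H]1C(=O)NCC(C)C | intermediate
12 | dimethyl (1R,6R)-1-[(E)-hept-1-enyl]-6-(isobutylcarbamoyl)-3-pentyl-5-(tosylhydrazono)cyclohex-3-ene-2,2-dicarboxylate (C=N isomers) | CCCCC/C=C/[C@H]1C(C(=O)OC)(C(=O)OC)C(CCCCC)=CC(=NNS(=O)(=O)c2ccc(C)cc2)[C@@H]1C(=O)NCC(C)C | intermediate
13 | dimethyl (1R,5R,6R)-5-[1-(1,3,2-benzodioxaborol-2-yl)-2-tosylhydrazinyl]-1-[(E)-hept-1-enyl]-6-(isobutylcarbamoyl)-3-pentylcyclohex-3-ene-2,2-dicarboxylate (not isolated) | CCCCC/C=C/[C@H]1C(C(=O)OC)(C(=O)OC)C(CCCCC)=C[C@@H](N(NS(=O)(=O)c2ccc(C)cc2)B2Oc3ccccc3O2)[C@@H]1C(=O)NCC(C)C | intermediate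
14 | dimethyl (1R,5R,6R)-5-diazenyl-1-[(E)-hept-1-enyl]-6-(isobutylcarbamoyl)-3-pentylcyclohex-3-ene-2,2-dicarboxylate (not isolated) | CCCCC/C=C/[C@H]1C(C(=O)OC)(C(=O)OC)C(CCCCC)=C[C@@H](N=N)[C@@H]1C(=O)NCC(C)C | intermediate
15 | dimethyl (1R,3R,6S)-1-[(E)-hept-1-enyl]-6-(isobutylcarbamoyl)-3-pentylcyclohex-4-ene-2,2-dicarboxylate | CCCCC/C=C/[C@H]1C(C(=O)OC)(C(=O)OC)[C@H](CCCCC)C=C[C@@H]1C(=O)NCC(C)C | intermediate
16 | methyl (1R,2R,3R,6S)-1-[(E)-hept-1-enyl]-6-(isobutylcarbamoyl)-3-pentylcyclohex-4-ene-2-carboxylate | CCCCC/C=C/[C@H]1[C@H](C(=O)OC)[C@H](CCCCC)C=C[C@@H]1C(=O)NCC(C)C | intermediate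
17 | (1R,2R,3R,6S)-1-[(E)-hept-1-enyl]-N2,N6-diisobutyl-3-pentylcyclohex-4-ene-2,6-dicarboxamide; systematic: (1R,2R,3S,6R)-2-[(E)-hept-1-enyl]-N1,N3-bis(2-methylpropyl)-6-pentylcyclohex-4-ene-1,3-dicarboxamide | CCCCC/C=C/[C@H]1[C@H](C(=O)NCC(C)C)[C@H](CCCCC)C=C[C@@H]1C(=O)NCC(C)C | target

**Step count**

Total: 9 steps. Longest linear sequence: 8 steps (1 → 3 → 6 → 9 → 11 → 12 → 15 → 16 → 17).

**Steps most likely to fail**

Step 4. The fully substituted, hindered malonate anion may add too slowly to the β-pentyl alkynoate, so that base-induced isomerisation or oligomerisation of 7 takes over. Alternatively the thioester enolate of 8 may fragment by retro-Michael loss of the stabilised C2 carbanion before it cyclises. The fallback sets out from 6 and comes back at 9. The alkyne is replaced by its more electrophilic allene isomer, methyl octa-2,3-dienoate F1, made from hexanoyl chloride, methyl (triphenylphosphoranylidene)acetate and Et3N. With Cs2CO3 in MeCN the malonate of 6 should add to the central allene carbon and give, after protonation, the isolable β,γ-unsaturated triester F2, in which C4 is an sp3 CH2 so that no alkene geometry restricts ring closure. F2 is then cyclised on its own with t-BuOK in THF at low temperature to the pentylidene ketone F3, and DBU brings the exocyclic double bond into conjugation to give 9.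

Step 7. Hydride may be delivered to C5 of the hydrazone from the upper face, or the hydrazone of this β-keto amide may form sluggishly; in the first case the diazene carries nitrogen on the lower face and the C3 epimer results. The fallback sets out from 11 and comes back at 15. The ketone itself is reduced under Luche conditions (NaBH4, CeCl3·7H2O, MeOH, −78 °C). The same upper-face hydride preference would now place the hydroxyl group on the lower face, cis to the C6 amide, in the allylic alcohol F4. Mitsunobu displacement with 2-nitrobenzenesulfonylhydrazide (PPh3, diethyl azodicarboxylate, THF, −30 °C) inverts C5 and gives the N-allyl sulfonylhydrazine F5. On warming, F5 loses the sulfinic acid to give diazene 14 and then 15 by the same suprafacial hydrogen shift. Because this sequence inverts C5 and step 7 does not, the two routes are stereochemically complementary.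

Step 3. The silyl ketene thioacetal may attack the remote δ-carbon (1,6-addition), or the catalyst may discriminate the alkenyl substituent poorly, which would erode regio- or enantioselectivity. The fallback sets out from 2 and comes back at 6. Dimethyl malonate is added to commercial (2E,4E)-deca-2,4-dienal (CCCCC/C=C/C=C/C=O) under iminium catalysis with a diarylprolinol trimethylsilyl ether, using the catalyst enantiomer that gives the S-adduct; this should give the aldehyde F6. Pinnick oxidation (NaClO2, NaH2PO4, 2-methylbut-2-ene, t-BuOH/H2O) gives the acid F7, and thioesterification with 2-methylpropane-2-thiol (DCC, DMAP, CH2Cl2) returns 6.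

**Further compounds**

F1 | step 4 | methyl octa-2,3-dienoate | CCCCC=C=CC(=O)OC
F2 | step 4 | dimethyl 2-[(S,E)-1-(2-tert-butylsulfanyl-2-oxoethyl)oct-2-enyl]-2-[1-(2-methoxy-2-oxoethyl)hex-1-enyl]malonate | CCCCC/C=C/[C@@H](C(C(=O)OC)(C(=O)OC)C(=CCCCC)CC(=O)OC)CC(=O)SC(C)(C)C
F3 | step 4 | dimethyl (1R,6R)-6-(tert-butylsulfanylcarbonyl)-1-[(E)-hept-1-enyl]-5-oxo-3-pentylidenecyclohexane-2,2-dicarboxylate | CCCCC/C=C/[C@H]1C(C(=O)OC)(C(=O)OC)C(=CCCCC)CC(=O)[C@@H]1C(=O)SC(C)(C)C
F4 | step 7 | dimethyl (1R,5S,6R)-1-[(E)-hept-1-enyl]-5-hydroxy-6-(isobutylcarbamoyl)-3-pentylcyclohex-3-ene-2,2-dicarboxylate | CCCCC/C=C/[C@H]1C(C(=O)OC)(C(=O)OC)C(CCCCC)=C[C@H](O)[C@@H]1C(=O)NCC(C)C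
F5 | step 7 | dimethyl (1R,5R,6R)-1-[(E)-hept-1-enyl]-6-(isobutylcarbamoyl)-5-[1-(2-nitrophenylsulfonyl)hydrazinyl]-3-pentylcyclohex-3-ene-2,2-dicarboxylate | CCCCC/C=C/[C@H]1C(C(=O)OC)(C(=O)OC)C(CCCCC)=C[C@@H](N(N)S(=O)(=O)c2ccccc2[N+](=O)[O-])[C@@H]1C(=O)NCC(C)C
F6 | step 3 | dimethyl 2-[(S,E)-1-(2-oxoethyl)oct-2-enyl]malonate | CCCCC/C=C/[C@@H](C(C(=O)OC)C(=O)OC)CC=O
F7 | step 3 | (3S,4E)-3-[bis(methoxycarbonyl)methyl]dec-4-enoic acid | CCCCC/C=C/[C@@H](C(C(=O)OC)C(=O)OC)CC(=O)O
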